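**Strategy**

Everything rests on cutting the benzylic C6–O7 bond of ring B (C1, C5, C6, O7, C8 of the 3,7-dioxabicyclo[3.3.0]octane) back to a plain 3,4-dimethoxybenzyl group. The key step, a DDQ-mediated dehydrogenative C–H etherification, exploits the para-methoxy-activated C6 methylene and the cis C8 hydroxymethyl on C1: hydride abstraction and capture of the cation close ring B and set C6 in one operation. The precursor is a monocyclic tetrahydrofuran (ring A) carrying the tertiary alcohol, the hydroxymethyl group and the benzyl group; a tosylate on its other aryl ring switches off the competing C2–H. Ring A arises by Sharpless epoxidation and 5-endo opening of an enediol made from an Evans-derived lactone.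

Key step: step 8

Remark: the tartrate enantiomer in step 7 is assigned by the empirical Sharpless rule (L-(+)-tartrate gives the 2S-type epoxide of a primary allylic alcohol), which is assumed to hold for this substrate with its neighbouring stereocentre.

**Route**

Step 1
Reactants: 1 3-(3,4-dimethoxyphenyl)propanoic acid; 2 (4S)-4-benzyl-1,3-oxazolidin-2-one
Product: 4 (4S)-4-benzyl-3-[3-(3,4-dimethoxyphenyl)propanoyl]-1,3-oxazolidin-2-one, via mixed pivalic anhydride 3 (not isolated)
Conditions: pivaloyl chloride, Et3N, THF, −20 °C; then LiCl, 2, −20 °C to rt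
Reagents that add atoms: none
Why: Mixed-anhydride N-acylation of the LiCl-activated oxazolidinone attaches the Evans auxiliary; no stereocentre is formed.

Step 2
Reactants: 4 (4S)-4-benzyl-3-[3-(3,4-dimethoxyphenyl)propanoyl]-1,3-oxazolidin-2-one
Product: 6 tert-butyl (3R)-4-[(4S)-4-benzyl-2-oxo-1,3-oxazolidin-3-yl]-3-(3,4-dimethoxybenzyl)-4-oxobutanoate, via sodium Z-enolate 5 (not isolated)
Conditions: NaN(SiMe3)2, THF, −78 °C; tert-butyl bromoacetate, −78 to −40 °C
Reagents that add atoms: tert-butyl bromoacetate, CC(C)(C)OC(=O)CBr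
Why: Evans asymmetric alkylation: the chelated Z-enolate is alkylated on the face opposite the C4 benzyl group of the auxiliary, which sets the future C5 centre as (R).

Step 3
Reactants: 6 tert-butyl (3R)-4-[(4S)-4-benzyl-2-oxo-1,3-oxazolidin-3-yl]-3-(3,4-dimethoxybenzyl)-4-oxobutanoate
Product: 8 (4R)-4-(3,4-dimethoxybenzyl)oxolan-2-one, via hydroxy ester 7 (not isolated)
Conditions: LiBH4, THF, MeOH (1 equiv), 0 °C; aqueous work-up; then CF3CO2H, CH2Cl2, rt
Reagents that add atoms: none
Why: Reductive cleavage of the imide by LiBH4 spares the tert-butyl ester, and acid then removes the tert-butyl group and lactonises the γ-hydroxy acid without touching the stereocentre.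

Step 4
Reactants: 9 vanillin (4-hydroxy-3-methoxybenzaldehyde)
Product: 10 4-formyl-2-methoxyphenyl 4-methylbenzenesulfonate
Conditions: TsCl, Et3N, DMAP (cat.), CH2Cl2, 0 °C to rt
Reagents that add atoms: 4-methylbenzenesulfonyl chloride, Cc1ccc(cc1)S(=O)(=O)Cl
Why: Sulfonylation of the phenol gives a protecting group that should survive every later step and makes this aryl ring electron-poor for step 8.

Step 5
Reactants: 8 (4R)-4-(3,4-dimethoxybenzyl)oxolan-2-one; 10 4-formyl-2-methoxyphenyl 4-methylbenzenesulfonate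
Product: 14 (3E,4R)-4-(3,4-dimethoxybenzyl)-3-[3-methoxy-4-(tosyloxy)benzylidene]oxolan-2-one, via lithium enolate 11 (not isolated), via lithium aldolate 12 (not isolated), via aldol mesylate 13 (not isolated)
Conditions: LiN(iPr)2, THF, −78 °C; 10, −78 °C; then MsCl, −78 to 0 °C; then DBU, 0 °C to rt
Reagents that add atoms: none
Why: Aldol addition of the lactone enolate, mesylation of the aldolate and E1cB elimination (aldol condensation) should give the conjugated (E)-benzylidene lactone, the thermodynamically preferred geometry, with C4 untouched.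

Step 6
Reactants: 14 (3E,4R)-4-(3,4-dimethoxybenzyl)-3-[3-methoxy-4-(tosyloxy)benzylidene]oxolan-2-one
Product: 15 (2E,3R)-3-(3,4-dimethoxybenzyl)-2-[3-methoxy-4-(tosyloxy)benzylidene]butane-1,4-diol
Conditions: iBu2AlH (4.5 equiv), CH2Cl2, −78 to 0 °C; aq. potassium sodium tartrate (KNaC4H4O6) work-up
Reagents that add atoms: none
Why: 1,2-Reduction of the conjugated lactone by iBu2AlH should give the allylic–homoallylic diol without changing the alkene geometry or cleaving the aryl sulfonate.

Step 7
Reactants: 15 (2E,3R)-3-(3,4-dimethoxybenzyl)-2-[3-methoxy-4-(tosyloxy)benzylidene]butane-1,4-diol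
Product: 17 4-[(2R,3S,4S)-4-(3,4-dimethoxybenzyl)-3-hydroxy-3-(hydroxymethyl)oxolan-2-yl]-2-methoxyphenyl 4-methylbenzenesulfonate, via epoxy diol 16 (not isolated)
Conditions: Ti(OiPr)4 (20 mol %), L-(+)-diethyl tartrate (24 mol %), tBuOOH (2 equiv, in decane), 4 Å MS, CH2Cl2, −20 °C; then CSA (10 mol %), 0 °C to rt
Reagents that add atoms: tert-butyl hydroperoxide, CC(C)(C)OO
Why: Katsuki–Sharpless asymmetric epoxidation of the allylic alcohol (the L-(+)-tartrate sets the (2S,3S)-epoxide by reagent control) and acid-catalysed 5-endo opening of the epoxide at its benzylic carbon by the homoallylic hydroxyl, with inversion, close ring A and set C1 (S) and C2 (R) with the aryl group cis to the tertiary hydroxyl.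

Step 8
Reactants: 17 4-[(2R,3S,4S)-4-(3,4-dimethoxybenzyl)-3-hydroxy-3-(hydroxymethyl)oxolan-2-yl]-2-methoxyphenyl 4-methylbenzenesulfonate
Product: 19 4-[(1S,2R,5R,6S)-6-(3,4-dimethoxyphenyl)-1-hydroxy-3,7-dioxabicyclo[3.3.0]octan-2-yl]-2-methoxyphenyl 4-methylbenzenesulfonate, via benzylic cation 18 (not isolated)
Conditions: DDQ (1.2 equiv), 4 Å MS, CH2Cl2, 0 °C to rt, in the dark
Reagents that add atoms: none
Why: DDQ forms a charge-transfer complex with the electron-rich dimethoxyphenyl ring and abstracts hydride from the benzylic methylene, which gives the para-methoxy-stabilised cation 18; the C8 hydroxyl, held cis to the side chain on ring A, captures it. The closest known reaction type is the DDQ-mediated oxidative benzylic C–H etherification (cross-dehydrogenative C–O coupling) that turns benzyl-substituted tetrahydrofuran lignans into furofurans. Ring B closes in a 5-exo-trig mode (oxygen onto the trigonal cation carbon, the aryl π-system exocyclic), and only the cis-fused bicycle can form. The new C6 centre is controlled by C5: in the cis-fused transition state the aryl group turns away from the C4 methylene of ring A and should end exo, which is (S). The step needs site selectivity between two benzylic positions and restraint from a second oxidation; the tosylate makes the other aryl ring too electron-poor for hydride loss at C2, and the product C6–H lies on the concave face, poorly aligned with the arene, so a small excess of DDQ should stop at 19.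

Step 9
Reactants: 19 4-[(1S,2R,5R,6S)-6-(3,4-dimethoxyphenyl)-1-hydroxy-3,7-dioxabicyclo[3.3.0]octan-2-yl]-2-methoxyphenyl 4-methylbenzenesulfonate
Product: 20 (1S,2R,5R,6S)-6-(3,4-dimethoxyphenyl)-2-(4-hydroxy-3-methoxyphenyl)-3,7-dioxabicyclo[3.3.0]octan-1-ol
Conditions: KOH, MeOH/THF/H2O, 55 °C; then aq. NH4Cl to pH 7
Reagents that add atoms: none
Why: Alkaline hydrolysis of the aryl sulfonate (hydroxide attack at sulfur) frees the phenol, while the benzylic ethers and the tertiary alcohol are inert to base.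

**Compound list**

1 | 3-(3,4-dimethoxyphenyl)propanoic acid | COc1ccc(CCC(=O)O)cc1OC | starting material
2 | (4S)-4-benzyl-1,3-oxazolidin-2-one | O=C1N[C@@H](Cc2ccccc2)CO1 | starting material
3 | 3-(3,4-dimethoxyphenyl)propanoic pivalic anhydride (not isolated) | COc1ccc(CCC(=O)OC(=O)C(C)(C)C)cc1OC | intermediate
4 | (4S)-4-benzyl-3-[3-(3,4-dimethoxyphenyl)propanoyl]-1,3-oxazolidin-2-one | COc1ccc(CCC(=O)N2[C@@H](Cc3ccccc3)COC2=O)cc1OC | intermediate
5 | sodium (Z)-enolate of 4 (not isolated) | COc1ccc(C/C=C(\[O-])N2[C@@H](Cc3ccccc3)COC2=O)cc1OC.[Na+] | intermediate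
6 | tert-butyl (3R)-4-[(4S)-4-benzyl-2-oxo-1,3-oxazolidin-3-yl]-3-(3,4-dimethoxybenzyl)-4-oxobutanoate | COc1ccc(C[C@H](CC(=O)OC(C)(C)C)C(=O)N2[C@@H](Cc3ccccc3)COC2=O)cc1OC | intermediate
7 | tert-butyl (3R)-3-(3,4-dimethoxybenzyl)-4-hydroxybutanoate (not isolated) | COc1ccc(C[C@H](CC(=O)OC(C)(C)C)CO)cc1OC | intermediate
8 | (4R)-4-(3,4-dimethoxybenzyl)oxolan-2-one | COc1ccc(C[C@@H]2CC(=O)OC2)cc1OC | intermediate
9 | vanillin (4-hydroxy-3-methoxybenzaldehyde) | COc1cc(C=O)ccc1O | starting material
10 | 4-formyl-2-methoxyphenyl 4-methylbenzenesulfonate | COc1cc(C=O)ccc1OS(=O)(=O)c1ccc(C)cc1 | intermediate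
11 | lithium enolate of 8 (not isolated) | COc1ccc(C[C@H]2COC([O-])=C2)cc1OC.[Li+] | intermediate
12 | lithium alkoxide of (3S,4R)-4-(3,4-dimethoxybenzyl)-3-{hydroxy[3-methoxy-4-(tosyloxy)phenyl]methyl}oxolan-2-one, 3,4-trans, both carbinol epimers (not isolated) | COc1ccc(C[C@H]2COC(=O)[C@@H]2C([O-])c2ccc(OS(=O)(=O)c3ccc(C)cc3)c(OC)c2)cc1OC.[Li+] | intermediate
13 | methanesulfonate of the aldol adduct, (3S,4R), both carbinol epimers (not isolated) | COc1ccc(C[C@H]2COC(=O)[C@@H]2C(OS(C)(=O)=O)c2ccc(OS(=O)(=O)c3ccc(C)cc3)c(OC)c2)cc1OC | intermediate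
14 | (3E,4R)-4-(3,4-dimethoxybenzyl)-3-[3-methoxy-4-(tosyloxy)benzylidene]oxolan-2-one | COc1ccc(C[C@H]2COC(=O)/C2=C/c2ccc(OS(=O)(=O)c3ccc(C)cc3)c(OC)c2)cc1OC | intermediate
15 | (2E,3R)-3-(3,4-dimethoxybenzyl)-2-[3-methoxy-4-(tosyloxy)benzylidene]butane-1,4-diol | COc1ccc(C[C@@H](CO)/C(CO)=C\c2ccc(OS(=O)(=O)c3ccc(C)cc3)c(OC)c2)cc1OC | intermediate
16 | 4-[(2S,3S)-3-[(2S)-1-(3,4-dimethoxyphenyl)-3-hydroxypropan-2-yl]-3-(hydroxymethyl)oxiran-2-yl]-2-methoxyphenyl 4-methylbenzenesulfonate (not isolated) | COc1ccc(C[C@@H](CO)[C@@]2(CO)O[C@H]2c2ccc(OS(=O)(=O)c3ccc(C)cc3)c(OC)c2)cc1OC | intermediate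
17 | 4-[(2R,3S,4S)-4-(3,4-dimethoxybenzyl)-3-hydroxy-3-(hydroxymethyl)oxolan-2-yl]-2-methoxyphenyl 4-methylbenzenesulfonate | COc1cc([C@H]2OC[C@H](Cc3ccc(OC)c(OC)c3)[C@]2(O)CO)ccc1OS(=O)(=O)c1ccc(C)cc1 | intermediate
18 | benzylic cation of 17 at the dimethoxybenzyl carbon, as ion pair with the 2,3-dichloro-5,6-dicyano-4-hydroxyphenolate anion (not isolated) | COc1cc([C@H]2OC[C@H]([CH+]c3ccc(OC)c(OC)c3)[C@]2(O)CO)ccc1OS(=O)(=O)c1ccc(C)cc1.[O-]c1c(Cl)c(Cl)c(O)c(C#N)c1C#N | intermediate
19 | 4-[(1S,2R,5R,6S)-6-(3,4-dimethoxyphenyl)-1-hydroxy-3,7-dioxabicyclo[3.3.0]octan-2-yl]-2-methoxyphenyl 4-methylbenzenesulfonate | COc1cc([C@H]2OC[C@@H]3[C@@H](c4ccc(OC)c(OC)c4)OC[C@]23O)ccc1OS(=O)(=O)c1ccc(C)cc1 | intermediate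
20 | (1S,2R,5R,6S)-6-(3,4-dimethoxyphenyl)-2-(4-hydroxy-3-methoxyphenyl)-3,7-dioxabicyclo[3.3.0]octan-1-ol | COc1cc([C@H]2OC[C@@H]3[C@@H](c4ccc(OC)c(OC)c4)OC[C@]23O)ccc1O | target

**Totals and risks**

Total step count: 9. Longest linear sequence: 8 steps (steps 1 to 3 and 5 to 9, from compound 1); step 4 is a one-step side branch.

Step 8. What may go wrong is a second hydride abstraction from the new benzylic ether C6–H of the product, loss of the C5 proton from the cation to give a styrene, or incomplete exo selectivity in the ring closure. The fallback sets out from 17 and comes back at 19, with no oxidant present when the ring closes. The benzylic methylene is oxidised on purpose to the ketone level with DDQ (2.5 equiv) in wet CH2Cl2, which should give the aryl ketone F1 (in equilibrium with its cyclic hemiketal). Luche reduction (NaBH4, CeCl3·7H2O, MeOH, −78 °C) then gives the benzylic alcohol F2 as a mixture of carbinol epimers. Catalytic CSA in CH2Cl2 at 0 °C ionises this alcohol and the C8 hydroxyl closes ring B by cyclodehydration, the classical furofuran end-game, to give 19.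

Step 7. What may go wrong is erosion of facial selectivity in the oxygen transfer, because the resident stereocentre and the second hydroxyl (which can also bind titanium) may oppose the tartrate, or partial loss of stereospecificity when the epoxide opens at the benzylic carbon. The fallback sets out from 15 and comes back at 17. Both hydroxyls are silylated (TBSCl, imidazole, DMF) to give the bis-silyl ether F3. A chiral-dioxirane epoxidation under pure reagent control (enantiomer of the fructose-derived Shi ketone, chosen by the spiro transition-state model, KHSO5 as 2KHSO5·KHSO4·K2SO4, K2CO3, MeCN/dimethoxymethane/water, 0 °C) gives the silylated epoxide F4. HF·pyridine in THF then removes both silyl groups and the acid closes ring A through 16 to give 17.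

Step 5. What may go wrong is γ-deprotonation at C4 by DBU, which would racemise that centre or move the double bond into the ring, and incomplete E selectivity in the elimination. The fallback sets out from 8 and comes back at 14. Enolate phosphorylation and 1,3-phosphorus shift (LiN(iPr)2, ClP(O)(OEt)2, then a second equivalent of LiN(iPr)2, THF, −78 °C) give the α-phosphono lactone F5. Horner–Wadsworth–Emmons olefination with 10 (KOtBu, THF, 0 °C) then gives 14 under conditions in which the only base present is the weakly basic phosphonate anion.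

**Further compounds**

F1 | step 8 | 4-[(2R,3S,4S)-4-(3,4-dimethoxybenzoyl)-3-hydroxy-3-(hydroxymethyl)oxolan-2-yl]-2-methoxyphenyl 4-methylbenzenesulfonate | COc1cc([C@H]2OC[C@H](C(=O)c3ccc(OC)c(OC)c3)[C@]2(O)CO)ccc1OS(=O)(=O)c1ccc(C)cc1
F2 | step 8 | 4-[4-[(3,4-dimethoxyphenyl)(hydroxy)methyl]-3-hydroxy-3-(hydroxymethyl)oxolan-2-yl]-2-methoxyphenyl 4-methylbenzenesulfonate, ring configuration as in 17, both carbinol epimers | COc1cc([C@H]2OC[C@H](C(O)c3ccc(OC)c(OC)c3)[C@]2(O)CO)ccc1OS(=O)(=O)c1ccc(C)cc1
F3 | step 7 | bis(tert-butyldimethylsilyl) ether of 15 | COc1ccc(C[C@@H](CO[Si](C)(C)C(C)(C)C)/C(CO[Si](C)(C)C(C)(C)C)=C\c2ccc(OS(=O)(=O)c3ccc(C)cc3)c(OC)c2)cc1OC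
F4 | step 7 | bis(tert-butyldimethylsilyl) ether of 16 | COc1ccc(C[C@@H](CO[Si](C)(C)C(C)(C)C)[C@@]2(CO[Si](C)(C)C(C)(C)C)O[C@H]2c2ccc(OS(=O)(=O)c3ccc(C)cc3)c(OC)c2)cc1OC
F5 | step 5 | diethyl [(4S)-4-(3,4-dimethoxybenzyl)-2-oxooxolan-3-yl]phosphonate, C3 as either epimer | COc1ccc(C[C@H]2COC(=O)C2P(=O)(OCC)OCC)cc1OC
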